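The amounts of intermediate read so far stay close to the scatter: the zeta run held 1.2 % and 1.3 % beside 18.2 % and 10.8 % of starting material at 5.00 d and 8.00 d, and the delta run reads 0.6 % at 1.67 d and 0.2 % at 10.0 d, against a scatter of 0.5 percentage points.

the same everywhere: starting material 1.5 M
- zeta: coupling partner 1.8 M; protic impurity 0.20 M; temperature 45 °C; run made earlier
- delta: coupling partner 1.8 M; protic impurity 0.45 M; temperature 78 °C; run made earlier
- cedar: coupling partner 1.80 M; protic impurity 0.300 M; temperature 90 °C; time 10 d
- ash: coupling partner 1.80 M; protic impurity 0.300 M; temperature 30 °C; time 10 d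
- maple: coupling partner 1.80 M; protic impurity 0.300 M; temperature 60 °C; time 10 d

| run | time / d | intermediate / % | product / % | starting material / % |
|---|---|---|---|---|
| zeta | 5.00 | 1.2 | 69.3 | 18.2 |
| zeta | 8.00 | 1.3 | 77.9 | 10.8 |
| zeta | 12.0 | 0 | 82.4 | 5.0 |
| zeta | 20.0 | 0 | 86.7 | 2.1 |
| zeta | 40.0 | 0 | 88.6 | 0.1 |
| zeta | 60.0 | 0 | 88.6 | 0.9 |
| delta | 0.833 | 0 | 85.5 | 0.8 |
| delta | 1.67 | 0.6 | 86.7 | 0.2 |
| delta | 2.50 | 0 | 87.2 | 0.4 |
| delta | 4.00 | 0 | 87.3 | 0 |
| delta | 8.00 | 0 | 86.0 | 0 |
| delta | 10.0 | 0.2 | 86.9 | 0.8 |

(each reading ± 0.5 percentage points)



- which flask leads in amount of intermediate, in percent of the starting material charged ("all alike" within 1.5 percentage points) (cedar / ash / maple / all alike)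
- how much intermediate is there at the end, in percent of the starting material charged: cedar
- how much intermediate is there at the end, in percent of the starting material charged: ash
- how much intermediate is there at the end, in percent of the starting material charged: maple

The dispute concerns ash, the cold flask at 30 °C, where starting material should remain at 10 d. One chemist keeps the ratio of intermediate to starting material as zeta shows it; pooling the two readings gives 0.0862.

I hold the other view. The intermediate sits between a step that makes it and a step that removes it, a steady-state balance, and I assume that the making step consumes coupling partner. The ratio should then follow the partner still present. So I define the holding number h: intermediate over starting material, per molar of coupling partner left. If each starting material lost took one partner, zeta had 0.518 M left around those readings, which gives h = 0.167 M⁻¹.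

Now I go round twice for ash. With the partner at its charge of 1.80 M, the ratio would be 0.301. But if about half of the starting material is gone, as the forecast expects, the partner falls to 1.05 M. Putting that back gives a ratio of 0.175 and 8.75 % of intermediate. I give h no temperature dependence, as the delta readings of intermediate lie too near the scatter to show how it moves.

The forecast takes the first side, calling the intermediate “roughly at steady state”. It names ash as leader, with 3.5 % there, 0 % in cedar and 0.1 % in maple. My figure for ash is higher.

The simulation gives 14.3 % in ash, 0 % in cedar and 0 % in maple, so ash leads.

    coupling partner + protic impurity → quenched reagent (k = 2.39 × 10⁻⁴ M⁻¹ min⁻¹, Ea = 70.0 kJ mol⁻¹)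
    2 starting material → homo dimer (k = 1.30 × 10⁻⁴ M⁻¹ min⁻¹, Ea = 102 kJ mol⁻¹)
    starting material + coupling partner → intermediate + by-product (k = 0.00109 M⁻¹ min⁻¹, Ea = 96.0 kJ mol⁻¹)
    intermediate → product (k = 0.00839 min⁻¹, Ea = 111 kJ mol⁻¹)
    (constants at 60 °C)

Ash at 10 d holds 46 % of its starting material and 56 % of its coupling partner, so its h is 0.307 M⁻¹, twice the zeta reading. My h carried no temperature dependence, but the step from intermediate to product has one, and it is part of the difference between the flasks: with it taken off, the gap between cedar and ash shrinks from 14 points to 5.6 points. The fixed ratio comes near the flask late in ash, with 16.3 % of the coupling partner left: at 100 d, 0.322 % over 4.49 % gives 0.0717, close to the forecast's 0.08.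

In the neighbour of cedar, charged with 0.075 M of protic impurity, h times the partner left (24 % of charge) times the starting material left (0 %) gives 0 %. The computed flask holds 0 %.

The numbers in the tables stem from a simulated flask for an exercise.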